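## Analysis of the target

The target is a C25 chain with an acetate, closed at one end by a trimethylcyclohexanol (ring A) and at the other by a 4-substituted furan-2(5H)-one. The chain carbons are lettered Ca (on ring carbon C1) to Cj (on butenolide C4); Cc carries a methyl group and Cg the acetoxymethyl group. There are only two stereocentres, and they are adjacent: the tertiary carbinol C1 (R) and the methyl-bearing C6 (S). The hydroxyl and the C6 methyl are trans, so the C6 hydrogen is cis to the hydroxyl. C1 is fully substituted and wedged between the quaternary C2 (gem-dimethyl) and C6. Three alkenes have fixed geometry: Cc=Cd (E), Cg=Ch (Z, with CH2OAc cis to Ci) and Ci=Cj (E), the last two conjugated with the butenolide alkene. The butenolide (acidic OCH2, extended Michael acceptor), the allylic acetate and the tertiary alcohol are the sensitive groups, so the conjugated end should be made late and under near-neutral conditions. The hard part is ring A: adding a chain nucleophile to the corresponding trimethylcyclohexanone would be racemic and has no reliable bias toward the trans isomer. The plan rests on one feature: C1 and C6 are the two carbons of the tetrasubstituted alkene of (2,6,6-trimethylcyclohex-1-en-1-yl)methanol, whose CH2OH carbon is Ca. Ring A is therefore the product of a net syn addition of OH (to C1) and H (to C6) across that alkene, which a cis-epoxide can relay.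

## Retrosynthetic reasoning

**Acetate and silyl ether (31 ⇒ 30 ⇒ 29).** The acetate is put on last. In diol 30 the primary allylic hydroxyl is the only one that can be acylated at a useful rate, so the C1 hydroxyl needs no protection at that point. 30 comes from the C1 silyl ether 29; the small silyl group is there only to carry the C1 oxygen through organomagnesium chemistry.

**Cf–Cg and Ch–Ci (29 ⇒ 19 + 24 + 23).** Both bonds to the Cg=Ch unit are cut, which turns that unit into propargyl alcohol 24. Forward, an anti carbometalation of the alkoxide of 24 by the organomagnesium reagent from bromide 19 sets the Z geometry through chelation. A cross-coupling with iodide 23 then adds the butenolide with its E alkene already in place. Cutting here and not at Ci=Cj avoids an olefination next to the base-sensitive lactone and joins three fragments in one operation.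

**Iodovinyl butenolide (23 ⇒ 22 ⇒ 20 + 21).** The C4–Cj bond is cut. The bromide of 20 is a vinylogous acyl halide and couples readily with one tin of distannane 21. Tin–iodine exchange on 22 then gives 23 with the E geometry retained.

**Functional group changes at Cf and C1 (19 ⇒ 18 ⇒ 17 ⇒ 16).** The bromide needed for the organomagnesium reagent is traced back to a protected primary alcohol. Cf must be an ether, not a halide, while the sulfonyl carbanion is in play, because that carbanion would displace a halide at Cf intramolecularly.

**Ca–Cb (16 ⇒ 15 ⇒ 9 + 14).** This cut is the natural place to divide ring from chain. Ca is a CH2 on a carbinol carbon, which is the oxidation pattern of an opened terminal epoxide. The forward reaction is attack of the α-carbanion of allylic sulfone 14 on the CH2 of spiro-epoxide 9. It forms the bond, regenerates the C1 hydroxyl and leaves the C1 configuration untouched. The sulfonyl group is then removed reductively with the Cc=Cd alkene kept in place.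

**Sulfone (14 ⇒ 12 ⇒ 11 ⇒ 10).** The E trisubstituted alkene is not built but inherited. Allylic oxidation of the gem-dimethyl alkene of 11 at the methyl trans to the chain gives 12, and the hydroxyl is exchanged for the sulfonyl group.

**Spiro-epoxide and C6 (9 ⇒ 7 ⇒ 6 ⇒ 5 ⇒ 4).** 9 is the dehydration product of 1,2-diol 7. The C6–H bond of 6 is made by hydrogenating the exocyclic alkene of 5 under the direction of the C1 hydroxyl, which places hydrogen cis to OH. 5 comes from epoxide 4 by base-induced elimination toward the C6 methyl. This cleaves the C6–O bond and keeps the C1–O bond.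

**Key disconnection (4 ⇒ 3 ⇒ 2 ⇒ 1).** The oxirane of 3 is a temporary ring. Its C1–O bond survives into the target and its C6–O bond is given up later. It is formed by reagent-controlled epoxidation of the achiral allylic alcohol 2 on one enantiotopic face. The CH2OH group that directs the reagent is Ca itself, so nothing has to be added or removed to make the directing group. 2 is one reduction away from the commercial aldehyde 1, so the risk of the route sits in the epoxidation.

## Alternatives that were turned down

**Alternative 1:** Here the Cg=Ch alkene is disconnected inside a temporary five-membered lactone. The forward key step adds the primary hydroxyl of the hydroxy ketone (5E)-1-hydroxy-8-[(1R,6S)-1-hydroxy-2,2,6-trimethylcyclohexyl]-6-methyloct-5-en-2-one A2 to the cumulated ylide ketenylidenetriphenylphosphorane A3. The resulting ester ylide closes on the ketone by intramolecular Wittig reaction to give 4-{(E)-6-[(1R,6S)-1-hydroxy-2,2,6-trimethylcyclohexyl]-4-methylhex-3-en-1-yl}furan-2(5H)-one A1. The lactone would then be reduced to the lactol, the masked enal olefinated to form Ci=Cj with the real butenolide, and the freed CH2OH acetylated.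
- For it: the ring forces CH2O and Ci to be cis, which is a firmer guarantee of the Z geometry than chelation in a carbometalation. The sequence is metal-free and A1 is a robust, isolable compound.
- Against it: A2 already contains ring A, so the approach says nothing about C1 and C6. Once the lactol is opened, the Z hydroxy enal can isomerise. The Ci=Cj olefination needs a butenolide-stabilised phosphorus reagent, whose E selectivity is uncertain and whose base threatens the lactone. It also costs about three more steps than a three-component coupling.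
- Comparison: Alternative 1 is stronger on the certainty of the Cg=Ch geometry. The chosen route gives that up for a one-flask construction of both diene bonds, and spends its stereochemical effort on ring A, which this alternative does not address.

**Alternative 2:** This cuts Cf–Cg and Ch–Ci around propargyl alcohol 24. The organomagnesium reagent 25 adds anti to the magnesium alkoxide of 24 under copper catalysis. After exchange to zinc, the alkenylmetal is coupled with iodide 23 under palladium catalysis to give 4-{(1E,3Z,7E)-4-(hydroxymethyl)-8-methyl-10-[(1R,6S)-2,2,6-trimethyl-1-(trimethylsilyloxy)cyclohexyl]deca-1,3,7-trien-1-yl}furan-2(5H)-one A4, which is compound 29 of the route.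
- For it: it is convergent, sets the Z alkene and introduces the sensitive butenolide late.
- Against it as the organising idea: no ring closes and no stereocentre is made. The C16 fragment with C1 and C6 must already exist, so the real difficulty of the target is left unassigned. The one-flask operation also consumes a precious organomagnesium reagent.
- Comparison: on the chain this move is as good as any, and it is not rejected: the chosen route uses it as step 18. What the chosen strategy adds is a defined origin for ring A and its two stereocentres.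

**Alternative 3:** This disconnects the ring bond C1–C2 by a cationic cyclisation. An engineered squalene–hopene cyclase (a class two, protonation-dependent terpene cyclase) would protonate the terminal alkene of (2E,6E)-farnesol A6, close ring A, shift hydride from C1 to C6 and capture the C1 cation as the hydroxyl. The product would be (E)-5-[(1R,6S)-1-hydroxy-2,2,6-trimethylcyclohexyl]-3-methylpent-2-en-1-ol A5.
- For it: one step from a commodity terpene would deliver ring A, both stereocentres, the E alkene Cc=Cd and a hydroxyl handle. On step economy it is clearly stronger than the thirteen steps the chosen route needs to reach the comparable diol 17.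
- Against it: it needs an enzyme variant that stops after one ring although the next alkene of A6 is poised to continue to bicyclic products. The hydroxyl must also enter C1 on the face the hydride has just left (H at C6 cis to OH), which is not the antiperiplanar course that a concerted shift and capture would follow. Neither property can be predicted from structure; both would have to be found by screening. A5 also ends at Ce, one carbon short of Cf, so the chain extension would have to be redesigned.
- Comparison: the chosen strategy is longer but uses shelf reagents and an empirical facial rule that can be applied in advance.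

Key step: step 2

## Route

Remark: the absolute sense of step 2 is assigned from the empirical tartrate rule, not from a model of the catalyst; compounds 10, 21 and 24 are taken as catalogue chemicals.

Step 1
Reactants: 1 β-cyclocitral (2,6,6-trimethylcyclohex-1-ene-1-carbaldehyde)
Product: 2 β-cyclogeraniol, (2,6,6-trimethylcyclohex-1-en-1-yl)methanol
Conditions: NaBH4, MeOH, 0 °C
Reagents that add atoms: none
Why: Borohydride 1,2-reduction of an unsaturated aldehyde; the fully substituted β-carbon disfavours conjugate addition, so the allylic alcohol should form cleanly.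

Step 2
Reactants: 2 β-cyclogeraniol
Product: 3 [(1R,6R)-2,2,6-trimethyl-7-oxabicyclo[4.1.0]heptan-1-yl]methanol
Conditions: Ti(OiPr)4 (1.0 equiv), diethyl D-(−)-tartrate (1.2 equiv), t-BuOOH (2 equiv, anhydrous), 4 Å sieves, CH2Cl2, −20 °C; aq Na2SO4 work-up
Reagents that add atoms: tert-butyl hydroperoxide, CC(C)(C)OO
Why: Katsuki–Sharpless asymmetric epoxidation: isopropoxide exchange loads the alkoxide of 2 and the tert-butylperoxo ligand onto one titanium of the dimeric titanium tartrate, and the alkene attacks the activated peroxide oxygen along the O–O axis in a concerted spiro transition state. The closest known cases are the epoxidations of cyclohex-1-enylmethanols and of tetrasubstituted allylic alcohols with this catalyst; the extra demand here is the quaternary C2 beside C1. The oxirane closes in a single suprafacial oxygen-atom transfer (a [2+1] addition with both C–O bonds made from the same face), which fixes the cis fusion and so the relation of C1 to C6. Their absolute configuration is set by the tartrate: by the empirical rule, L-(+)-tartrate gives the 2S epoxy alcohol whenever the CIP order at that carbon is oxirane O > second oxirane carbon > CH2OH > remaining substituent, as it is here, so the D-(−)-ester is expected to give (1R,6R)-3, and the sign would be checked on 3 through its MTPA esters before going on. The only selectivity needed is between the two enantiotopic faces, because 2 is achiral and has one alkene; binding through the CH2OH group, which is chain carbon Ca, is what holds the alkene in the chiral pocket. Stoichiometric titanium and sieves are proposed because hindered tetrasubstituted substrates turn over slowly, and a non-acidic work-up protects the fully substituted oxirane.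

Step 3
Reactants: 3 [(1R,6R)-2,2,6-trimethyl-7-oxabicyclo[4.1.0]heptan-1-yl]methanol
Product: 4 tert-butyl(dimethyl){[(1R,6R)-2,2,6-trimethyl-7-oxabicyclo[4.1.0]heptan-1-yl]methoxy}silane
Conditions: t-BuMe2SiCl, imidazole, DMF, rt
Reagents that add atoms: tert-butyldimethylsilyl chloride, CC(C)(C)[Si](C)(C)Cl
Why: Standard silylation of a primary alcohol; the bulky silyl ether later keeps this oxygen from binding aluminium or iridium and screens the Ca hydrogens.

Step 4
Reactants: 4 tert-butyl(dimethyl){[(1R,6R)-2,2,6-trimethyl-7-oxabicyclo[4.1.0]heptan-1-yl]methoxy}silane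
Product: 5 (1S)-1-({[tert-butyl(dimethyl)silyl]oxy}methyl)-2,2-dimethyl-6-methylidenecyclohexan-1-ol
Conditions: Et2Al(tmp) (from lithium 2,2,6,6-tetramethylpiperidide and Et2AlCl), toluene, 0 °C → rt
Reagents that add atoms: none
Why: Epoxide-to-allylic-alcohol isomerisation by a dialkylaluminium amide: aluminium binds the oxirane oxygen and the amide nitrogen removes a syn β-hydrogen through a six-membered transition state. The C6 methyl hydrogens are the least hindered and always syn, so the C6–O bond breaks and the C1–O bond keeps its configuration (the descriptor changes to S only because the CIP ranking changes); C2 has no hydrogen and the Ca hydrogens are screened by the silyl group.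

Step 5
Reactants: 5 (1S)-1-({[tert-butyl(dimethyl)silyl]oxy}methyl)-2,2-dimethyl-6-methylidenecyclohexan-1-ol
Product: 6 (1R,6S)-1-({[tert-butyl(dimethyl)silyl]oxy}methyl)-2,2,6-trimethylcyclohexan-1-ol
Conditions: [Ir(cod)(PCy3)(py)]PF6 (5 mol%), H2 (1 atm), CH2Cl2, 0 °C → rt
Reagents that add atoms: none
Why: Hydroxyl-directed homogeneous hydrogenation: the tertiary allylic hydroxyl binds the cationic iridium centre and both hydrogens enter the exocyclic alkene from the hydroxyl face, so the new C6–H is cis to OH and the methyl trans (6S). The hindered silyl ether oxygen should not compete as a ligand.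

Step 6
Reactants: 6 (1R,6S)-1-({[tert-butyl(dimethyl)silyl]oxy}methyl)-2,2,6-trimethylcyclohexan-1-ol
Product: 7 (1R,6S)-1-(hydroxymethyl)-2,2,6-trimethylcyclohexan-1-ol
Conditions: Bu4NF, THF, rt
Reagents that add atoms: none
Why: Fluoride cleavage of the silyl ether; nothing else in 6 responds to fluoride.

Step 7
Reactants: 7 (1R,6S)-1-(hydroxymethyl)-2,2,6-trimethylcyclohexan-1-ol
Product: 9 (3R,8S)-4,4,8-trimethyl-1-oxaspiro[2.5]octane, via primary tosylate 8 (not isolated)
Conditions: NaH (2.2 equiv), THF, 0 °C; then 1-(4-methylbenzenesulfonyl)imidazole, 0 °C → rt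
Reagents that add atoms: none
Why: One-flask epoxide formation from a 1,2-diol: the primary alkoxide is sulfonylated selectively and the neighbouring tertiary alkoxide displaces the tosylate in a 3-exo-tet closure (intramolecular Williamson reaction). Substitution takes place at the CH2 carbon only, so C1 keeps its configuration.

Step 8
Reactants: 10 4-methylpent-3-en-1-ol
Product: 11 tert-butyl(dimethyl)[(4-methylpent-3-en-1-yl)oxy]silane
Conditions: t-BuMe2SiCl, imidazole, CH2Cl2, rt
Reagents that add atoms: tert-butyldimethylsilyl chloride, CC(C)(C)[Si](C)(C)Cl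
Why: Standard silylation; Cf must be an ether here because a halide at Cf would be displaced intramolecularly by the sulfonyl carbanion of step 11.

Step 9
Reactants: 11 tert-butyl(dimethyl)[(4-methylpent-3-en-1-yl)oxy]silane
Product: 12 (2E)-5-{[tert-butyl(dimethyl)silyl]oxy}-2-methylpent-2-en-1-ol
Conditions: SeO2 (cat.), t-BuOOH, salicylic acid (cat.), CH2Cl2, rt
Reagents that add atoms: tert-butyl hydroperoxide, CC(C)(C)OO
Why: SeO2-catalysed allylic oxidation (ene reaction, then [2,3]-sigmatropic shift) attacks the more substituted alkene terminus and, in a gem-dimethyl alkene, the methyl trans to the chain, which gives the E allylic alcohol. Any enal from over-oxidation can be returned to 12 with NaBH4.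

Step 10
Reactants: 12 (2E)-5-{[tert-butyl(dimethyl)silyl]oxy}-2-methylpent-2-en-1-ol
Product: 14 {[(3E)-5-(benzenesulfonyl)-4-methylpent-3-en-1-yl]oxy}(tert-butyl)dimethylsilane, via allylic mesylate 13 (not isolated)
Conditions: MsCl, Et3N, THF, −20 °C; then PhSO2Na, Bu4NI (cat.), DMF, rt
Reagents that add atoms: sodium benzenesulfinate, [Na+].[O-]S(=O)c1ccccc1
Why: The allylic mesylate is displaced in the same flask by sulfinate at sulfur (through the allylic iodide) in an SN2 reaction at the primary carbon. This gives the sulfone directly and does not touch the E alkene.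

Step 11
Reactants: 14 {[(3E)-5-(benzenesulfonyl)-4-methylpent-3-en-1-yl]oxy}(tert-butyl)dimethylsilane; 9 (3R,8S)-4,4,8-trimethyl-1-oxaspiro[2.5]octane
Product: 15 (1R,6S)-1-[(3E)-2-(benzenesulfonyl)-6-{[tert-butyl(dimethyl)silyl]oxy}-3-methylhex-3-en-1-yl]-2,2,6-trimethylcyclohexan-1-ol (both epimers at the sulfonyl carbon)
Conditions: 14, n-BuLi, THF–HMPA, −78 °C; then 9, −78 °C → rt
Reagents that add atoms: none
Why: Alkylation of an α-sulfonyl allyl carbanion by an epoxide: the lithiated sulfone reacts at its α-carbon (Cb) with the CH2 terminus of 9, forming the Ca–Cb bond and releasing the C1 alkoxide without touching C1. The new centre at Cb is formed as a mixture that step 12 erases.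

Step 12
Reactants: 15 (1R,6S)-1-[(3E)-2-(benzenesulfonyl)-6-{[tert-butyl(dimethyl)silyl]oxy}-3-methylhex-3-en-1-yl]-2,2,6-trimethylcyclohexan-1-ol
Product: 16 (1R,6S)-1-[(3E)-6-{[tert-butyl(dimethyl)silyl]oxy}-3-methylhex-3-en-1-yl]-2,2,6-trimethylcyclohexan-1-ol
Conditions: PdCl2(dppp) (5 mol%), LiBHEt3 (3 equiv), THF, 0 °C
Reagents that add atoms: none
Why: Palladium-catalysed reductive desulfonylation of an allylic sulfone: zerovalent palladium ionises the C–S bond to an allylpalladium species and hydride from the borohydride takes its place. This reagent pair is the one known to put hydrogen on the carbon that carried sulfur while keeping the double bond in place and E; the hydroxyl is carried as its lithium alkoxide.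

Step 13
Reactants: 16 (1R,6S)-1-[(3E)-6-{[tert-butyl(dimethyl)silyl]oxy}-3-methylhex-3-en-1-yl]-2,2,6-trimethylcyclohexan-1-ol
Product: 17 (3E)-6-[(1R,6S)-1-hydroxy-2,2,6-trimethylcyclohexyl]-4-methylhex-3-en-1-ol
Conditions: Bu4NF, THF, rt
Reagents that add atoms: none
Why: Fluoride desilylation of the primary silyl ether.

Step 14
Reactants: 17 (3E)-6-[(1R,6S)-1-hydroxy-2,2,6-trimethylcyclohexyl]-4-methylhex-3-en-1-ol
Product: 18 (1R,6S)-1-[(3E)-6-bromo-3-methylhex-3-en-1-yl]-2,2,6-trimethylcyclohexan-1-ol
Conditions: CBr4, PPh3, CH2Cl2, 0 °C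
Reagents that add atoms: carbon tetrabromide, BrC(Br)(Br)Br
Why: Appel reaction: the primary alcohol is activated as an alkoxyphosphonium ion and displaced by bromide (SN2). The crowded tertiary hydroxyl at C1 cannot be activated at a comparable rate.

Step 15
Reactants: 18 (1R,6S)-1-[(3E)-6-bromo-3-methylhex-3-en-1-yl]-2,2,6-trimethylcyclohexan-1-ol
Product: 19 {[(1R,6S)-1-[(3E)-6-bromo-3-methylhex-3-en-1-yl]-2,2,6-trimethylcyclohexyl]oxy}trimethylsilane
Conditions: Me3SiOTf, 2,6-lutidine, CH2Cl2, −78 → 0 °C
Reagents that add atoms: trimethylsilyl trifluoromethanesulfonate, C[Si](C)(C)OS(=O)(=O)C(F)(F)F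
Why: Silylation with a silyl triflate, which is needed for a hydroxyl flanked by a quaternary and a tertiary carbon. The small trimethylsilyl group masks the acidic O–H for the organomagnesium step and comes off under mild conditions.

Step 16
Reactants: 20 4-bromofuran-2(5H)-one; 21 (E)-1,2-bis(tributylstannyl)ethene
Product: 22 4-[(E)-2-(tributylstannyl)ethenyl]furan-2(5H)-one
Conditions: Pd(PPh3)4 (5 mol%), 21 (2.5 equiv), toluene, 70 °C
Reagents that add atoms: none
Why: Stille coupling at a vinylogous acyl bromide: oxidative addition to the C4–Br bond is fast, and the excess of distannane ensures that only one tin is exchanged, leaving the E stannyl alkene.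

Step 17
Reactants: 22 4-[(E)-2-(tributylstannyl)ethenyl]furan-2(5H)-one
Product: 23 4-[(E)-2-iodoethenyl]furan-2(5H)-one
Conditions: I2, CH2Cl2, 0 °C
Reagents that add atoms: iodine, II
Why: Iododestannylation, an ipso substitution at the sp2 carbon that retains the alkene geometry.

Step 18
Reactants: 19 {[(1R,6S)-1-[(3E)-6-bromo-3-methylhex-3-en-1-yl]-2,2,6-trimethylcyclohexyl]oxy}trimethylsilane; 23 4-[(E)-2-iodoethenyl]furan-2(5H)-one; 24 propargyl alcohol (prop-2-yn-1-ol)
Product: 29 4-{(1E,3Z,7E)-4-(hydroxymethyl)-8-methyl-10-[(1R,6S)-2,2,6-trimethyl-1-(trimethylsilyloxy)cyclohexyl]deca-1,3,7-trien-1-yl}furan-2(5H)-one, via C16 alkylmagnesium bromide 25 (not isolated), via chloromagnesium propargyl alkoxide 26 (not isolated), via alkenylmagnesium chelate 27 (not isolated), via alkenylzinc chloride 28 (not isolated)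
Conditions: 19, Mg, THF, 40 °C; 24, i-PrMgCl, THF, −20 °C; combine, CuI (10 mol%), −10 °C → rt; ZnCl2, 0 °C; 23, Pd(PPh3)4 (5 mol%), rt
Reagents that add atoms: none
Why: Copper-catalysed carbomagnesiation of a propargylic alkoxide followed by Negishi coupling. The alkyl group adds to the alkyne carbon next to CH2O and magnesium to the terminal carbon in an anti sense, because the alkoxide holds magnesium in a five-membered chelate; this puts the Ch–metal bond cis to CH2O and the C16 chain trans. Exchange to zinc and palladium-catalysed coupling with 23 replace the metal with retention at both alkenyl carbons, which gives the 3Z,1E diene, and the organozinc does not attack the lactone.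

Step 19
Reactants: 29 4-{(1E,3Z,7E)-4-(hydroxymethyl)-8-methyl-10-[(1R,6S)-2,2,6-trimethyl-1-(trimethylsilyloxy)cyclohexyl]deca-1,3,7-trien-1-yl}furan-2(5H)-one
Product: 30 4-{(1E,3Z,7E)-4-(hydroxymethyl)-10-[(1R,6S)-1-hydroxy-2,2,6-trimethylcyclohexyl]-8-methyldeca-1,3,7-trien-1-yl}furan-2(5H)-one
Conditions: HF·pyridine, pyridine, THF, 0 °C → rt
Reagents that add atoms: none
Why: Fluoride cleavage of the tertiary trimethylsilyl ether under buffered conditions that leave the butenolide, the diene and the allylic alcohol alone.

Step 20
Reactants: 30 4-{(1E,3Z,7E)-4-(hydroxymethyl)-10-[(1R,6S)-1-hydroxy-2,2,6-trimethylcyclohexyl]-8-methyldeca-1,3,7-trien-1-yl}furan-2(5H)-one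
Product: 31 4-{(1E,3Z,7E)-4-(acetoxymethyl)-10-[(1R,6S)-1-hydroxy-2,2,6-trimethylcyclohexyl]-8-methyldeca-1,3,7-trien-1-yl}furan-2(5H)-one (the target, CNP0366059.1)
Conditions: Ac2O, pyridine, DMAP (cat.), CH2Cl2, 0 °C
Reagents that add atoms: acetic anhydride, CC(=O)OC(C)=O
Why: Acylation of the primary allylic alcohol; the hindered tertiary hydroxyl at C1 does not react under these conditions, so no protection is needed.

## Compound list

1 | β-cyclocitral | O=CC1=C(C)CCCC1(C)C | starting material
2 | β-cyclogeraniol, (2,6,6-trimethylcyclohex-1-en-1-yl)methanol | OCC1=C(C)CCCC1(C)C | intermediate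
3 | [(1R,6R)-2,2,6-trimethyl-7-oxabicyclo[4.1.0]heptan-1-yl]methanol | OC[C@@]12O[C@]1(C)CCCC2(C)C | intermediate
4 | tert-butyl(dimethyl){[(1R,6R)-2,2,6-trimethyl-7-oxabicyclo[4.1.0]heptan-1-yl]methoxy}silane | CC(C)(C)[Si](C)(C)OC[C@@]12O[C@]1(C)CCCC2(C)C | intermediate
5 | (1S)-1-({[tert-butyl(dimethyl)silyl]oxy}methyl)-2,2-dimethyl-6-methylidenecyclohexan-1-ol | CC(C)(C)[Si](C)(C)OC[C@@]1(O)C(=C)CCCC1(C)C | intermediate
6 | (1R,6S)-1-({[tert-butyl(dimethyl)silyl]oxy}methyl)-2,2,6-trimethylcyclohexan-1-ol | CC(C)(C)[Si](C)(C)OC[C@@]1(O)[C@@H](C)CCCC1(C)C | intermediate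
7 | (1R,6S)-1-(hydroxymethyl)-2,2,6-trimethylcyclohexan-1-ol | OC[C@@]1(O)[C@@H](C)CCCC1(C)C | intermediate
8 | [(1R,6S)-1-hydroxy-2,2,6-trimethylcyclohexyl]methyl 4-methylbenzenesulfonate (present as its sodium alkoxide) | Cc1ccc(cc1)S(=O)(=O)OC[C@@]1(O)[C@@H](C)CCCC1(C)C | intermediate
9 | (3R,8S)-4,4,8-trimethyl-1-oxaspiro[2.5]octane | O1C[C@]12[C@@H](C)CCCC2(C)C | intermediate
10 | 4-methylpent-3-en-1-ol | CC(C)=CCCO | starting material
11 | tert-butyl(dimethyl)[(4-methylpent-3-en-1-yl)oxy]silane | CC(C)=CCCO[Si](C)(C)C(C)(C)C | intermediate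
12 | (2E)-5-{[tert-butyl(dimethyl)silyl]oxy}-2-methylpent-2-en-1-ol | OC/C(C)=C/CCO[Si](C)(C)C(C)(C)C | intermediate
13 | (2E)-5-{[tert-butyl(dimethyl)silyl]oxy}-2-methylpent-2-en-1-yl methanesulfonate | CS(=O)(=O)OC/C(C)=C/CCO[Si](C)(C)C(C)(C)C | intermediate
14 | {[(3E)-5-(benzenesulfonyl)-4-methylpent-3-en-1-yl]oxy}(tert-butyl)dimethylsilane | O=S(=O)(C/C(C)=C/CCO[Si](C)(C)C(C)(C)C)c1ccccc1 | intermediate
15 | (1R,6S)-1-[(3E)-2-(benzenesulfonyl)-6-{[tert-butyl(dimethyl)silyl]oxy}-3-methylhex-3-en-1-yl]-2,2,6-trimethylcyclohexan-1-ol | O=S(=O)(c1ccccc1)C(C[C@@]1(O)[C@@H](C)CCCC1(C)C)/C(C)=C/CCO[Si](C)(C)C(C)(C)C | intermediate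
16 | (1R,6S)-1-[(3E)-6-{[tert-butyl(dimethyl)silyl]oxy}-3-methylhex-3-en-1-yl]-2,2,6-trimethylcyclohexan-1-ol | CC(C)(C)[Si](C)(C)OCC/C=C(\C)CC[C@@]1(O)[C@@H](C)CCCC1(C)C | intermediate
17 | (3E)-6-[(1R,6S)-1-hydroxy-2,2,6-trimethylcyclohexyl]-4-methylhex-3-en-1-ol | OCC/C=C(\C)CC[C@@]1(O)[C@@H](C)CCCC1(C)C | intermediate
18 | (1R,6S)-1-[(3E)-6-bromo-3-methylhex-3-en-1-yl]-2,2,6-trimethylcyclohexan-1-ol | BrCC/C=C(\C)CC[C@@]1(O)[C@@H](C)CCCC1(C)C | intermediate
19 | {[(1R,6S)-1-[(3E)-6-bromo-3-methylhex-3-en-1-yl]-2,2,6-trimethylcyclohexyl]oxy}trimethylsilane | BrCC/C=C(\C)CC[C@@]1(O[Si](C)(C)C)[C@@H](C)CCCC1(C)C | intermediate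
20 | 4-bromofuran-2(5H)-one | BrC1=CC(=O)OC1 | starting material
21 | (E)-1,2-bis(tributylstannyl)ethene | CCCC[Sn](CCCC)(CCCC)/C=C/[Sn](CCCC)(CCCC)CCCC | starting material
22 | 4-[(E)-2-(tributylstannyl)ethenyl]furan-2(5H)-one | CCCC[Sn](CCCC)(CCCC)/C=C/C1=CC(=O)OC1 | intermediate
23 | 4-[(E)-2-iodoethenyl]furan-2(5H)-one | I/C=C/C1=CC(=O)OC1 | intermediate
24 | propargyl alcohol (prop-2-yn-1-ol) | C#CCO | starting material
25 | bromo{(3E)-4-methyl-6-[(1R,6S)-2,2,6-trimethyl-1-(trimethylsilyloxy)cyclohexyl]hex-3-en-1-yl}magnesium | Br[Mg]CC/C=C(\C)CC[C@@]1(O[Si](C)(C)C)[C@@H](C)CCCC1(C)C | intermediate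
26 | chloromagnesium prop-2-yn-1-olate | C#CCO[Mg]Cl | intermediate
27 | alkenylmagnesium chelate: 4-{(3E)-4-methyl-6-[(1R,6S)-2,2,6-trimethyl-1-(trimethylsilyloxy)cyclohexyl]hex-3-en-1-yl}-2,5-dihydro-1,2-oxamagnesole | [Mg]1OCC(=C1)CC/C=C(\C)CC[C@@]2(O[Si](C)(C)C)[C@@H](C)CCCC2(C)C | intermediate
28 | (Z)-alkenylzinc chloride of 27 (chloromagnesium alkoxide) | Cl[Zn]/C=C(\CO[Mg]Cl)CC/C=C(\C)CC[C@@]1(O[Si](C)(C)C)[C@@H](C)CCCC1(C)C | intermediate
29 | 4-{(1E,3Z,7E)-4-(hydroxymethyl)-8-methyl-10-[(1R,6S)-2,2,6-trimethyl-1-(trimethylsilyloxy)cyclohexyl]deca-1,3,7-trien-1-yl}furan-2(5H)-one | OC/C(=C\C=C\C1=CC(=O)OC1)CC/C=C(\C)CC[C@@]1(O[Si](C)(C)C)[C@@H](C)CCCC1(C)C | intermediate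
30 | 4-{(1E,3Z,7E)-4-(hydroxymethyl)-10-[(1R,6S)-1-hydroxy-2,2,6-trimethylcyclohexyl]-8-methyldeca-1,3,7-trien-1-yl}furan-2(5H)-one | OC/C(=C\C=C\C1=CC(=O)OC1)CC/C=C(\C)CC[C@@]1(O)[C@@H](C)CCCC1(C)C | intermediate
31 | 4-{(1E,3Z,7E)-4-(acetoxymethyl)-10-[(1R,6S)-1-hydroxy-2,2,6-trimethylcyclohexyl]-8-methyldeca-1,3,7-trien-1-yl}furan-2(5H)-one | CC(=O)OC/C(=C\C=C\C1=CC(=O)OC1)CC/C=C(\C)CC[C@@]1(O)[C@@H](C)CCCC1(C)C | target

## Step count and least certain steps

Total: 20 steps. Longest linear sequence: 15 steps (steps 1–7, 11–15 and 18–20).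

**Step 2 (key step).** Oxygen transfer to a tetrasubstituted alkene beside a quaternary carbon may be slow, so conversion may stall. The quaternary C2 may also disturb the usual binding geometry and erode enantioface selection. Prolonged contact with Lewis-acidic titanium may open the fully substituted oxirane.
Fallback (sets out from 2, comes back at 3): epoxidise 2 without chiral control, under hydroxyl direction, with VO(acac)2 and t-BuOOH to give racemic [(1R*,6R*)-2,2,6-trimethyl-7-oxabicyclo[4.1.0]heptan-1-yl]methanol F1. Esterify it with (2S)-2-methoxy-2-phenylacetic acid (carbodiimide, DMAP) and separate the two diastereomeric esters by chromatography or crystallisation. These are [(1R,6R)-2,2,6-trimethyl-7-oxabicyclo[4.1.0]heptan-1-yl]methyl (2S)-2-methoxy-2-phenylacetate F2 and its (1S,6S) diastereomer F3. Hydrolysis of F2 with LiOH in aqueous THF gives 3. Stereocontrol then comes from resolution instead of the catalyst.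

**Step 5.** Iridium may coordinate to the silyl ether oxygen instead of the tertiary hydroxyl and deliver hydrogen to the wrong face. The exocyclic double bond may also migrate into the ring before reduction, or the crowded alcohol may bind too weakly for the directed pathway to dominate.
Fallback (sets out from 5, comes back at 7): tether the hydride to the C1 oxygen. Silylation of 5 with chlorodi(propan-2-yl)silane and imidazole gives tert-butyl{[(1S)-1-{[di(propan-2-yl)silyl]oxy}-2,2-dimethyl-6-methylidenecyclohexyl]methoxy}dimethylsilane F4. Protonation of the exocyclic alkene with CF3CO2H in CH2Cl2 at low temperature generates the C6 cation, which takes hydride from silicon through a five-membered transition state, necessarily on the oxygen face. The resulting {[(1R,6S)-1-({[tert-butyl(dimethyl)silyl]oxy}methyl)-2,2,6-trimethylcyclohexyl]oxy}di(propan-2-yl)silyl trifluoroacetate F5 is not purified; Bu4NF removes both silicon groups and gives 7. This is an intramolecular ionic hydrogenation in place of a metal-directed one.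

**Step 11.** Substitution at Ca is slow because the CH2 sits on a carbon flanked by two branched centres. The sulfonyl carbanion may decompose or equilibrate before it alkylates, and 9 may be recovered or isomerised by the base.
Fallback (sets out from 9, comes back at 17; it also bypasses steps 8–10, 12 and 13): use a slimmer, more nucleophilic carbanion and build the alkene afterwards. 3-(Trimethylsilyl)prop-2-yn-1-yllithium (from 1-(trimethylsilyl)propyne and n-BuLi) opens 9 at CH2 to give (1R,6S)-2,2,6-trimethyl-1-[4-(trimethylsilyl)but-3-yn-1-yl]cyclohexan-1-ol F6. K2CO3 in MeOH gives (1R,6S)-1-(but-3-yn-1-yl)-2,2,6-trimethylcyclohexan-1-ol F7. Methylalumination with Me3Al and Cp2ZrCl2 (cat.) adds methyl and aluminium syn and gives the (E)-alkenyl(dimethyl)alane, carried as its aluminium alkoxide, F8. Conversion to the ate complex with n-BuLi and reaction with oxirane extends Cd by two carbons to give 17, with the E geometry fixed by the syn addition.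

**Step 12.** The two allyl termini are both secondary, so hydride may be delivered to Cd and move the double bond to Cb=Cc. Syn–anti interconversion of the allylpalladium intermediate may erode the E geometry. The C1 alkoxide may attack the allylpalladium intermediate and form a cyclic ether.
Fallback (sets out from 9 and 12, comes back at 16): reverse the polarity so that sulfur sits on Ca, where no allylic transposition is possible. PhSNa opens 9 to (1R,6S)-2,2,6-trimethyl-1-[(phenylsulfanyl)methyl]cyclohexan-1-ol F9, and oxidation with a peracid gives (1R,6S)-1-[(benzenesulfonyl)methyl]-2,2,6-trimethylcyclohexan-1-ol F10. In parallel, 12 is converted with CBr4 and PPh3 into {[(3E)-5-bromo-4-methylpent-3-en-1-yl]oxy}(tert-butyl)dimethylsilane F11. The dianion of F10 (two equivalents of n-BuLi) is alkylated by F11 to give (1R,6S)-1-[(3E)-1-(benzenesulfonyl)-6-{[tert-butyl(dimethyl)silyl]oxy}-3-methylhex-3-en-1-yl]-2,2,6-trimethylcyclohexan-1-ol F12. Sodium amalgam (Na/Hg) with Na2HPO4 in MeOH removes the now non-allylic sulfonyl group and gives 16.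

**Step 18.** The C16 organomagnesium reagent may be lost by deprotonating the alkyne C–H of the propargyl alkoxide. Exchange to zinc may be incomplete, leaving basic magnesium species that attack or deprotonate the butenolide. The magnesium alkoxide may add to the lactone, and the excess alkyne may couple with 23.
Fallback (sets out from 19 and 24, uses 22, comes back at 29): separate the operation into two isolable stages. The carbomagnesiation is quenched with I2 to give (2Z)-3-iodo-2-{(3E)-4-methyl-6-[(1R,6S)-2,2,6-trimethyl-1-(trimethylsilyloxy)cyclohexyl]hex-3-en-1-yl}prop-2-en-1-ol F13, which can be purified. A Stille coupling of F13 with stannane 22 (Pd(PPh3)4, CuI, DMF, rt) then forms the Ch–Ci bond under neutral conditions and gives 29. No organozinc or organomagnesium species meets the butenolide, and step 17 is not needed.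

## Further compounds

F1 | step 2 | racemic [(1R*,6R*)-2,2,6-trimethyl-7-oxabicyclo[4.1.0]heptan-1-yl]methanol | OCC12OC1(C)CCCC2(C)C
F2 | step 2 | [(1R,6R)-2,2,6-trimethyl-7-oxabicyclo[4.1.0]heptan-1-yl]methyl (2S)-2-methoxy-2-phenylacetate | CO[C@H](C(=O)OC[C@@]12O[C@]1(C)CCCC2(C)C)c1ccccc1
F3 | step 2 | [(1S,6S)-2,2,6-trimethyl-7-oxabicyclo[4.1.0]heptan-1-yl]methyl (2S)-2-methoxy-2-phenylacetate | CO[C@H](C(=O)OC[C@]12O[C@@]1(C)CCCC2(C)C)c1ccccc1
F4 | step 5 | tert-butyl{[(1S)-1-{[di(propan-2-yl)silyl]oxy}-2,2-dimethyl-6-methylidenecyclohexyl]methoxy}dimethylsilane | CC(C)(C)[Si](C)(C)OC[C@@]1(O[SiH](C(C)C)C(C)C)C(=C)CCCC1(C)C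
F5 | step 5 | {[(1R,6S)-1-({[tert-butyl(dimethyl)silyl]oxy}methyl)-2,2,6-trimethylcyclohexyl]oxy}di(propan-2-yl)silyl trifluoroacetate | CC(C)(C)[Si](C)(C)OC[C@@]1(O[Si](OC(=O)C(F)(F)F)(C(C)C)C(C)C)[C@@H](C)CCCC1(C)C
F6 | step 11 | (1R,6S)-2,2,6-trimethyl-1-[4-(trimethylsilyl)but-3-yn-1-yl]cyclohexan-1-ol | C[Si](C)(C)C#CCC[C@@]1(O)[C@@H](C)CCCC1(C)C
F7 | step 11 | (1R,6S)-1-(but-3-yn-1-yl)-2,2,6-trimethylcyclohexan-1-ol | C#CCC[C@@]1(O)[C@@H](C)CCCC1(C)C
F8 | step 11 | dimethylaluminium (1R,6S)-1-[(3E)-4-(dimethylalumanyl)-3-methylbut-3-en-1-yl]-2,2,6-trimethylcyclohexan-1-olate | C[Al](C)/C=C(\C)CC[C@@]1(O[Al](C)C)[C@@H](C)CCCC1(C)C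
F9 | step 12 | (1R,6S)-2,2,6-trimethyl-1-[(phenylsulfanyl)methyl]cyclohexan-1-ol | c2ccccc2SC[C@@]1(O)[C@@H](C)CCCC1(C)C
F10 | step 12 | (1R,6S)-1-[(benzenesulfonyl)methyl]-2,2,6-trimethylcyclohexan-1-ol | O=S(=O)(C[C@@]1(O)[C@@H](C)CCCC1(C)C)c1ccccc1
F11 | step 12 | {[(3E)-5-bromo-4-methylpent-3-en-1-yl]oxy}(tert-butyl)dimethylsilane | BrC/C(C)=C/CCO[Si](C)(C)C(C)(C)C
F12 | step 12 | (1R,6S)-1-[(3E)-1-(benzenesulfonyl)-6-{[tert-butyl(dimethyl)silyl]oxy}-3-methylhex-3-en-1-yl]-2,2,6-trimethylcyclohexan-1-ol | O=S(=O)(c1ccccc1)C(C/C(C)=C/CCO[Si](C)(C)C(C)(C)C)[C@@]1(O)[C@@H](C)CCCC1(C)C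
F13 | step 18 | (2Z)-3-iodo-2-{(3E)-4-methyl-6-[(1R,6S)-2,2,6-trimethyl-1-(trimethylsilyloxy)cyclohexyl]hex-3-en-1-yl}prop-2-en-1-ol | OC/C(=C\I)CC/C=C(\C)CC[C@@]1(O[Si](C)(C)C)[C@@H](C)CCCC1(C)C
A1 | alternative 1 | 4-{(E)-6-[(1R,6S)-1-hydroxy-2,2,6-trimethylcyclohexyl]-4-methylhex-3-en-1-yl}furan-2(5H)-one | O=C1OCC(CC/C=C(\C)CC[C@@]2(O)[C@@H](C)CCCC2(C)C)=C1
A2 | alternative 1 | (5E)-1-hydroxy-8-[(1R,6S)-1-hydroxy-2,2,6-trimethylcyclohexyl]-6-methyloct-5-en-2-one | OCC(=O)CC/C=C(\C)CC[C@@]1(O)[C@@H](C)CCCC1(C)C
A3 | alternative 1 | ketenylidenetriphenylphosphorane | O=C=C=P(c1ccccc1)(c1ccccc1)c1ccccc1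
A4 | alternative 2 | 4-{(1E,3Z,7E)-4-(hydroxymethyl)-8-methyl-10-[(1R,6S)-2,2,6-trimethyl-1-(trimethylsilyloxy)cyclohexyl]deca-1,3,7-trien-1-yl}furan-2(5H)-one | OC/C(=C\C=C\C1=CC(=O)OC1)CC/C=C(\C)CC[C@@]1(O[Si](C)(C)C)[C@@H](C)CCCC1(C)C
A5 | alternative 3 | (E)-5-[(1R,6S)-1-hydroxy-2,2,6-trimethylcyclohexyl]-3-methylpent-2-en-1-ol | OC/C=C(\C)CC[C@@]1(O)[C@@H](C)CCCC1(C)C
A6 | alternative 3 | (2E,6E)-farnesol | CC(C)=CCC/C(C)=C/CC/C(C)=C/CO
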